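**Strategy.** The seven-membered ring C1–C7 of the bicyclo[3.2.1]octane core, with oxygen at C2 and C4 and the quaternary centre C5 that bears prenyl and the bridge carbon C8, is cut into a 1-methoxy-3-silyloxydiene (C1–C4) and a vinylcarbenoid (C7–C6–C5). One rhodium-catalysed cyclopropanation/Cope sequence forms C1–C7 and C4–C5, closes the cycloheptadiene and sets C5 enantioselectively. Its precursors are an (E)-vinyldiazoacetate whose fully substituted vinyl terminus carries prenyl and the future C8 ester, and a (1E,3Z)-diene carrying the C1 methyl group. The dione is then unveiled oxidatively, C1 is closed onto the C5 ester, and ester equilibration, Grignard addition, C3 acylation and C8 reoxidation finish the target.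

Key step: step 5

Remark on numbering: the labels C1–C8 are those of the bicyclo[3.2.1]octane core of the target (C1 methyl bridgehead, C2–C4 dione bridge, C5 prenyl bridgehead, C6 CH2, C7 carbinol-bearing CH, C8 bridging ketone) and are used for every intermediate.

Remark on the catalyst: the enantiomer of Rh2(DOSP)4, dirhodium tetrakis[N-(4-dodecylbenzenesulfonyl)prolinate] (divalent rhodium), that furnishes the drawn configuration of 9 is the one used.

**Step 1**
Reactants: 1 dimethyl (E)-pent-2-enedioate; 2 1-bromo-3-methylbut-2-ene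
Product: 3 dimethyl (E)-4-(3-methylbut-2-en-1-yl)pent-2-enedioate (racemic)
Conditions: LiN(SiMe3)2 (1.0 equiv), THF, −78 °C; then 2, −78 to 0 °C
Reagents that add atoms: none
Why: Alkylation of the delocalised glutaconate anion (a vinylogous malonate) with the allylic bromide takes place at an ester α-carbon (enolate alkylation, SN2); the position of the remaining double bond and the new stereocentre are irrelevant because both isomers give the same anion in step 2.

**Step 2**
Reactants: 3 dimethyl (E)-4-(3-methylbut-2-en-1-yl)pent-2-enedioate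
Product: 4 dimethyl (E)-2-diazo-4-(3-methylbut-2-en-1-yl)pent-3-enedioate
Conditions: 4-acetamidobenzenesulfonyl azide, DBU, MeCN, 0 °C to rt
Reagents that add atoms: 4-acetamidobenzenesulfonyl azide, CC(=O)Nc1ccc(cc1)S(=O)(=O)N=[N+]=[N-]
Why: Regitz diazo transfer: DBU regenerates the delocalised anion, which can accept the diazo group only at its unsubstituted CH terminus, so the double bond ends up conjugated with the prenyl-bearing ester in the tiglate-like E geometry (ester of the future C5 trans to the diazo carbon, the future C7); only this geometric isomer is carried on because the vinyl geometry decides the configuration of C5 in step 5.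

**Step 3**
Reactants: 5 (E)-4-methoxybut-3-en-2-one
Product: 6 (E)-1-methoxypent-1-en-3-one
Conditions: LiN(iPr)2, THF, −78 °C; then MeI, DMPU, −78 to −40 °C
Reagents that add atoms: iodomethane, CI
Why: Kinetic α'-deprotonation of the β-methoxy enone at its methyl group and SN2 methylation of the lithium enolate (enolate alkylation); the E enol ether is not touched.

**Step 4**
Reactants: 6 (E)-1-methoxypent-1-en-3-one
Product: 7 (1E,3Z)-1-methoxy-3-(tert-butyldimethylsilyloxy)penta-1,3-diene
Conditions: TBSOTf, Et3N, Et2O, 0 °C
Reagents that add atoms: tert-butyldimethylsilyl trifluoromethanesulfonate, CC(C)(C)[Si](C)(C)OS(=O)(=O)C(F)(F)F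
Why: Soft enolisation of the ethyl ketone by silyl triflate and amine gives the 2-silyloxydiene (silyl enol ether formation), the Z enol ether (methyl cis to OSi) being the normal outcome for such ketones and the one wanted in step 5.

**Step 5**
Reactants: 4 dimethyl (E)-2-diazo-4-(3-methylbut-2-en-1-yl)pent-3-enedioate; 7 (1E,3Z)-1-methoxy-3-(tert-butyldimethylsilyloxy)penta-1,3-diene (3 equiv)
Product: 9 dimethyl (3R,4S,7S)-4-methoxy-7-methyl-3-(3-methylbut-2-en-1-yl)-6-(tert-butyldimethylsilyloxy)cyclohepta-1,5-diene-1,3-dicarboxylate, via cis-divinylcyclopropane 8 (not isolated)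
Conditions: Rh2(DOSP)4 (1 mol %, the antipode that gives (3R,4S,7S)-9), hexanes, 4 added slowly to 7, −40 °C to rt; then 65 °C
Reagents that add atoms: none
Why: Loss of dinitrogen from 4 gives the rhodium-bound donor–acceptor vinylcarbenoid, which is attacked by C1 of 7 (the nucleophilic terminus of the 2-silyloxydiene) and closes on C2 to the cis-divinylcyclopropane 8; warming then drives the Cope rearrangement through a boat transition state that breaks C2–C7 and forms C4–C5. The closest known reaction type is the rhodium-catalysed tandem cyclopropanation/Cope rearrangement of vinyldiazoacetates with oxygenated 1,3-dienes (formal (4+3) cycloaddition). The three-membered ring closes by stereospecific (2+1) carbenoid addition to C1=C2 and the seven-membered ring by the suprafacial [3,3]-sigmatropic shift of the cis-divinylcyclopropane. C5 is set by the catalyst, which fixes the absolute configuration of 8, and is relayed by the boat geometry with the (E)-vinyl group (ester outward, prenyl CH2 inward, hence the gentle heating); C4 follows from the 1E geometry of the diene (OMe outward, cis to the C5 ester) and C1 from retention of the 3Z geometry in the cyclopropanation (methyl on the face away from the two vinyl groups, cis to the C5 ester). The step needs attack on the C1=C2 bond and not on C3=C4 (secured by the OSi and vinylogous OMe donation that converge on C1 and by cation stabilisation at C2), the cis-divinyl arrangement (donor group cis to the alkene substituent, as is usual for donor–acceptor carbenoids), no vinylogous attack (blocked by the fully substituted C5) and intermolecular capture faster than reaction with the carbenoid's own prenyl group (excess diene, slow addition, hydrocarbon solvent).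

**Step 6**
Reactants: 9 dimethyl (3R,4S,7S)-4-methoxy-7-methyl-3-(3-methylbut-2-en-1-yl)-6-(tert-butyldimethylsilyloxy)cyclohepta-1,5-diene-1,3-dicarboxylate
Product: 11 dimethyl (3R)-7-methyl-3-(3-methylbut-2-en-1-yl)-4,6-dioxocyclohept-1-ene-1,3-dicarboxylate, via vinylogous methyl ester 10 (not isolated)
Conditions: DDQ (1.1 equiv), 2,6-lutidine, CH2Cl2, 0 °C; then 2 M HCl, THF, rt
Reagents that add atoms: water, O
Why: DDQ dehydrogenation of the silyl enol ether removes hydride from C4–H (allylic to the enol ether and α to OMe) and the silyl group, which gives the β-methoxy enone with the C4 oxygen retained, and acid hydrolysis of this vinylogous ester (water adds at C4, methanol leaves) frees the 2,4-dione; C5 is quaternary and unaffected, while C1 (and the position of the ring alkene) may equilibrate without consequence.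

**Step 7**
Reactants: 11 dimethyl (3R)-7-methyl-3-(3-methylbut-2-en-1-yl)-4,6-dioxocyclohept-1-ene-1,3-dicarboxylate
Product: 13 methyl 2,8-dihydroxy-1-methyl-5-(3-methylbut-2-en-1-yl)-4-oxobicyclo[3.2.1]octa-2,6-diene-7-carboxylate (C1 and C5 as in the target; 8-OH on the side of the C2–C4 bridge), via bicyclic trione enoate 12 (not isolated)
Conditions: LiN(iPr)2 (3.2 equiv), THF–DMPU, −78 to 0 °C; then MeOH, NaBH4, −20 °C
Reagents that add atoms: none
Why: Dieckmann-type Claisen condensation of a 1,3-diketone dianion: after C3 the C1–H is removed (a C1=C7 alkene isomer gives the same dienolate through C6–H), C1 attacks the C5 ester across the ring (5-(enolexo)-exo-trig for ring C1–C7–C6–C5–C8, 6-(enolendo)-exo-trig for ring C1–C2–C3–C4–C5–C8) and the product is held as its diketonate so that methoxide cannot reverse it, C1 being fixed by C5 because the one-carbon bridge can only span cis and the C6=C7 bond being kept so that no acidic C7–H competes; borohydride then reduces the strained, exposed C8 ketone in the same flask (hydride from the alkene side, opposite the anionic bridge; either C8 epimer would serve), which shields C8 from the nucleophiles of steps 8 and 9 and removes the risk of CO extrusion.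

**Step 8**
Reactants: 13 methyl 2,8-dihydroxy-1-methyl-5-(3-methylbut-2-en-1-yl)-4-oxobicyclo[3.2.1]octa-2,6-diene-7-carboxylate
Product: 15 methyl 2,8-dihydroxy-1-methyl-5-(3-methylbut-2-en-1-yl)-4-oxobicyclo[3.2.1]oct-2-ene-7-exo-carboxylate, via endo ester 14 (not isolated)
Conditions: NaBH4, NiCl2·6H2O (0.3 equiv), MeOH, 0 °C; filter; then NaOMe, MeOH, 60 °C
Reagents that add atoms: none
Why: Nickel boride Ni2B, formed from NaBH4 and NiCl2, reduces the conjugated, strained C6=C7 bond from the exo face while the isolated prenyl alkene stays (conjugate reduction), and reversible deprotonation of the ester by methoxide then moves the C7 ester from endo to the less hindered exo position (syn to C8, away from the anionic C2–C4 bridge), which sets C7 under thermodynamic control; the minor epimer can be resubmitted.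

**Step 9**
Reactants: 15 methyl 2,8-dihydroxy-1-methyl-5-(3-methylbut-2-en-1-yl)-4-oxobicyclo[3.2.1]oct-2-ene-7-exo-carboxylate
Product: 16 2,8-dihydroxy-7-exo-(2-hydroxypropan-2-yl)-1-methyl-5-(3-methylbut-2-en-1-yl)bicyclo[3.2.1]oct-2-en-4-one
Conditions: MeMgBr (8 equiv), THF, 0 °C to rt
Reagents that add atoms: methylmagnesium bromide, C[Mg]Br
Why: Double Grignard addition to the only ester gives the tertiary carbinol; the enol and the C8 hydroxyl are merely deprotonated, the diketonate is inert and no ketone is present, and C7 carries no acidifying group afterwards, so its configuration is locked.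

**Step 10**
Reactants: 16 2,8-dihydroxy-7-exo-(2-hydroxypropan-2-yl)-1-methyl-5-(3-methylbut-2-en-1-yl)bicyclo[3.2.1]oct-2-en-4-one; 17 (R)-2-methylbutanoic acid
Product: 19 2,8-dihydroxy-7-exo-(2-hydroxypropan-2-yl)-1-methyl-5-(3-methylbut-2-en-1-yl)-3-[(2R)-2-methylbutanoyl]bicyclo[3.2.1]oct-2-en-4-one, via enol ester 18 (not isolated)
Conditions: DCC, DMAP (1.2 equiv), CH2Cl2, 0 °C to rt
Reagents that add atoms: none
Why: Steglich-type O-acylation of the enolised dione followed by DMAP-mediated O-to-C acyl migration leads to the 2-acyl-1,3-dione as the thermodynamic product; the bis-neopentyl C8 hydroxyl and the tertiary hydroxyl are not acylated, and carbodiimide activation without added strong base should leave the α-stereocentre of the acid intact.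

**Step 11**
Reactants: 19 2,8-dihydroxy-7-exo-(2-hydroxypropan-2-yl)-1-methyl-5-(3-methylbut-2-en-1-yl)-3-[(2R)-2-methylbutanoyl]bicyclo[3.2.1]oct-2-en-4-one
Product: 20 (1S,5S,7S)-2-hydroxy-7-(2-hydroxypropan-2-yl)-1-methyl-5-(3-methylbut-2-en-1-yl)-3-[(2R)-2-methylbutanoyl]bicyclo[3.2.1]oct-2-ene-4,8-dione (CNP0201042.1)
Conditions: Dess–Martin periodinane, CH2Cl2, rt
Reagents that add atoms: none
Why: Dess–Martin oxidation of the only secondary alcohol restores the C8 ketone under neutral conditions as the last operation; the tertiary alcohol, the prenyl group and the enolised triketone (no hydrogen at C3) are not oxidised.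

**Compound list**

1 | dimethyl (E)-pent-2-enedioate | COC(=O)C/C=C/C(=O)OC | starting material
2 | 1-bromo-3-methylbut-2-ene | CC(C)=CCBr | starting material
3 | dimethyl (E)-4-(3-methylbut-2-en-1-yl)pent-2-enedioate, racemic | COC(=O)/C=C/C(CC=C(C)C)C(=O)OC | intermediate
4 | dimethyl (E)-2-diazo-4-(3-methylbut-2-en-1-yl)pent-3-enedioate | COC(=O)C(=[N+]=[N-])/C=C(\CC=C(C)C)C(=O)OC | intermediate
5 | (E)-4-methoxybut-3-en-2-one | CO/C=C/C(C)=O | starting material
6 | (E)-1-methoxypent-1-en-3-one | CCC(=O)/C=C/OC | intermediate
7 | (1E,3Z)-1-methoxy-3-(tert-butyldimethylsilyloxy)penta-1,3-diene | C/C=C(O[Si](C)(C)C(C)(C)C)/C=C/OC | intermediate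
8 | methyl 1-[(E)-2-(methoxycarbonyl)-5-methylhexa-1,4-dien-1-yl]-2-[(E)-2-methoxyethenyl]-3-methyl-2-(tert-butyldimethylsilyloxy)cyclopropane-1-carboxylate; both alkenyl groups and the C3 hydrogen on one face; ester, silyloxy and methyl on the other | COC(=O)[C@]1(/C=C(\CC=C(C)C)C(=O)OC)[C@H](C)[C@@]1(O[Si](C)(C)C(C)(C)C)/C=C/OC | intermediate
9 | dimethyl (3R,4S,7S)-4-methoxy-7-methyl-3-(3-methylbut-2-en-1-yl)-6-(tert-butyldimethylsilyloxy)cyclohepta-1,5-diene-1,3-dicarboxylate; C3 ester, C4 methoxy and C7 methyl all cis | COC(=O)C1=C[C@@](CC=C(C)C)(C(=O)OC)[C@@H](OC)C=C(O[Si](C)(C)C(C)(C)C)[C@H]1C | intermediate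
10 | dimethyl (3R)-4-methoxy-7-methyl-3-(3-methylbut-2-en-1-yl)-6-oxocyclohepta-1,4-diene-1,3-dicarboxylate; C7 drawn as carried over from 9, labile | COC(=O)C1=C[C@@](CC=C(C)C)(C(=O)OC)C(OC)=CC(=O)[C@H]1C | intermediate
11 | dimethyl (3R)-7-methyl-3-(3-methylbut-2-en-1-yl)-4,6-dioxocyclohept-1-ene-1,3-dicarboxylate; C7 drawn as carried over from 9, labile | COC(=O)C1=C[C@@](CC=C(C)C)(C(=O)OC)C(=O)CC(=O)[C@H]1C | intermediate
12 | methyl 2-hydroxy-1-methyl-5-(3-methylbut-2-en-1-yl)-4,8-dioxobicyclo[3.2.1]octa-2,6-diene-7-carboxylate; C1 and C5 as in the target | C1=C(O)[C@@]2(C)C(=O)[C@](CC=C(C)C)(C=C2C(=O)OC)C1=O | intermediate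
13 | methyl 2,8-dihydroxy-1-methyl-5-(3-methylbut-2-en-1-yl)-4-oxobicyclo[3.2.1]octa-2,6-diene-7-carboxylate; 8-OH on the side of the C2–C4 bridge | C1=C(O)[C@@]2(C)[C@@H](O)[C@](CC=C(C)C)(C=C2C(=O)OC)C1=O | intermediate
14 | methyl 2,8-dihydroxy-1-methyl-5-(3-methylbut-2-en-1-yl)-4-oxobicyclo[3.2.1]oct-2-ene-7-endo-carboxylate | C1=C(O)[C@@]2(C)[C@@H](O)[C@](CC=C(C)C)(C[C@H]2C(=O)OC)C1=O | intermediate
15 | methyl 2,8-dihydroxy-1-methyl-5-(3-methylbut-2-en-1-yl)-4-oxobicyclo[3.2.1]oct-2-ene-7-exo-carboxylate; ester syn to C8 | C1=C(O)[C@@]2(C)[C@@H](O)[C@](CC=C(C)C)(C[C@@H]2C(=O)OC)C1=O | intermediate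
16 | 2,8-dihydroxy-7-exo-(2-hydroxypropan-2-yl)-1-methyl-5-(3-methylbut-2-en-1-yl)bicyclo[3.2.1]oct-2-en-4-one | C1=C(O)[C@@]2(C)[C@@H](O)[C@](CC=C(C)C)(C[C@@H]2C(C)(C)O)C1=O | intermediate
17 | (R)-2-methylbutanoic acid | CC[C@@H](C)C(=O)O | starting material
18 | enol (2R)-2-methylbutanoate of 16 at the C2 oxygen | C1=C(OC(=O)[C@H](C)CC)[C@@]2(C)[C@@H](O)[C@](CC=C(C)C)(C[C@@H]2C(C)(C)O)C1=O | intermediate
19 | 2,8-dihydroxy-7-exo-(2-hydroxypropan-2-yl)-1-methyl-5-(3-methylbut-2-en-1-yl)-3-[(2R)-2-methylbutanoyl]bicyclo[3.2.1]oct-2-en-4-one | CC[C@@H](C)C(=O)C1=C(O)[C@@]2(C)[C@@H](O)[C@](CC=C(C)C)(C[C@@H]2C(C)(C)O)C1=O | intermediate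
20 | (1S,5S,7S)-2-hydroxy-7-(2-hydroxypropan-2-yl)-1-methyl-5-(3-methylbut-2-en-1-yl)-3-[(2R)-2-methylbutanoyl]bicyclo[3.2.1]oct-2-ene-4,8-dione | CC[C@@H](C)C(=O)C1=C(O)[C@@]2(C)C(=O)[C@](CC=C(C)C)(C[C@@H]2C(C)(C)O)C1=O | target

**Step count.** Total: 11 steps. Longest linear sequence: 9 steps (1 → 3 → 4 → 9 → 11 → 13 → 15 → 16 → 19 → 20); the diene branch (5 → 6 → 7) adds 2 steps.

**Steps most likely to fail**

Step 5. The bulky donor–acceptor carbenoid may fail to cyclopropanate the trisubstituted, methyl-bearing enol ether bond and divert into allylic C–H insertion, attack on the methoxyvinyl bond or capture by its own prenyl alkene. The stereochemical relay to C5 may also erode through a long-lived zwitterion. The fallback sets out from 5 and 4 and brings the C1 methyl in afterwards. Silylation of 5 (TBSOTf, Et3N) gives (E)-1-methoxy-3-(tert-butyldimethylsilyloxy)buta-1,3-diene F1, whose CH2 terminus belongs to the diene class established for this reaction. With 4 and Rh2(DOSP)4 (a single enantiomer, selected for the drawn configuration) it gives the cis-divinylcyclopropane F2 and, after Cope rearrangement, the cycloheptadiene lacking the C1 methyl F3. DDQ oxidation as in step 6 gives the vinylogous methyl ester F4. Kinetic α'-deprotonation with LiN(iPr)2 and methylation with MeI at −78 °C (enolate alkylation, faster than ring closure at this temperature) gives 10 as C1 epimers, both of which serve. The fallback comes back to the route at 10, which is hydrolysed to 11 as in the second stage of step 6.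

Step 7. The second deprotonation of the cyclic 1,3-diketone may stay incomplete, or intermolecular condensation and fragmentation of the strained bridged trione may compete before it is reduced. The fallback sets out from 10, isolated after the DDQ stage of step 6 instead of being hydrolysed. Kinetic α'-deprotonation of this vinylogous ester with LiN(iPr)2 at −78 °C gives a monoanion at C1, and Dieckmann closure onto the C5 ester (quenched cold with acetic acid) gives the bridged methyl enol ether F5. Hydrolysis of its enol ether with 2 M HCl in THF gives 12, where the fallback comes back to the route; 12 is reduced at once with NaBH4 as in the second stage of step 7.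

Step 6. Protodesilylation with β-elimination of methanol may outrun hydride abstraction, or DDQ may add at C3, so that the C4 oxygen is lost. The fallback sets out from 9 and accepts the elimination. Dilute HCl in THF gives the enone F6. Nucleophilic epoxidation (t-BuOOH, DBU) gives the α,β-epoxy ketone F7, drawn anti to the prenyl group; its configuration is of no consequence. Isomerisation of the epoxy ketone with Pd(PPh3)4 (zerovalent palladium) and 1,2-bis(diphenylphosphino)ethane in toluene at 80 °C gives the 1,3-dione 11, where the fallback comes back to the route.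

**Further compounds**

F1 | step 5 | (E)-1-methoxy-3-(tert-butyldimethylsilyloxy)buta-1,3-diene | CO/C=C/C(=C)O[Si](C)(C)C(C)(C)C
F2 | step 5 | methyl 1-[(E)-2-(methoxycarbonyl)-5-methylhexa-1,4-dien-1-yl]-2-[(E)-2-methoxyethenyl]-2-(tert-butyldimethylsilyloxy)cyclopropane-1-carboxylate, alkenyl groups cis | COC(=O)[C@]1(/C=C(\CC=C(C)C)C(=O)OC)C[C@@]1(O[Si](C)(C)C(C)(C)C)/C=C/OC
F3 | step 5 | dimethyl 4-methoxy-3-(3-methylbut-2-en-1-yl)-6-(tert-butyldimethylsilyloxy)cyclohepta-1,5-diene-1,3-dicarboxylate, C3 and C4 as in 9 | COC(=O)C1=C[C@@](CC=C(C)C)(C(=O)OC)[C@@H](OC)C=C(O[Si](C)(C)C(C)(C)C)C1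
F4 | step 5 | dimethyl 4-methoxy-3-(3-methylbut-2-en-1-yl)-6-oxocyclohepta-1,4-diene-1,3-dicarboxylate, C3 as in 9 | COC(=O)C1=C[C@@](CC=C(C)C)(C(=O)OC)C(OC)=CC(=O)C1
F5 | step 7 | methyl 4-methoxy-1-methyl-5-(3-methylbut-2-en-1-yl)-2,8-dioxobicyclo[3.2.1]octa-3,6-diene-7-carboxylate, C1 and C5 as in the target | O=C1[C@@]2(C)C(=O)[C@](CC=C(C)C)(C=C2C(=O)OC)C(OC)=C1
F6 | step 6 | dimethyl 7-methyl-3-(3-methylbut-2-en-1-yl)-6-oxocyclohepta-1,4-diene-1,3-dicarboxylate, C3 and C7 as in 9 | COC(=O)C1=C[C@@](CC=C(C)C)(C(=O)OC)C=CC(=O)[C@H]1C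
F7 | step 6 | dimethyl 4,5-epoxy-7-methyl-3-(3-methylbut-2-en-1-yl)-6-oxocyclohept-1-ene-1,3-dicarboxylate, epoxide anti to prenyl | COC(=O)C1=C[C@@](CC=C(C)C)(C(=O)OC)[C@H]2O[C@H]2C(=O)[C@H]1C
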